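**Plan**
- Retrosynthesis: the target is opened first at the bond between the ring N-methyl nitrogen and the stereogenic carbon (C3 of the C16 acyl unit), then at the lactam C–N bond, then at the N–CH2 bonds that tie two three-carbon arms to N,N'-dimethylbutane-1,4-diamine.
- Enabling feature: three atoms of the 17-membered ring (C1–C3 of a hexadecanoyl unit) are spanned by the fourteen-atom N–C3–N–C4–N–C3–N chain of spermine. One terminal nitrogen is the lactam nitrogen on C1 and the other, N-methylated, sits on C3. This β-amino lactam is the conjugate adduct of a free methylamino end to a hexadec-2-enoyl group on the other end.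
- Forward: the open chain is assembled in one line (Boc-protected bromopropyl arm onto the diamine, cyanoethylation, nitrile reduction, acylation with (E)-hexadec-2-enoic acid, Boc removal). The single ring is closed last by intramolecular aza-Michael addition.
- Stereochemistry: the only stereocentre (C3, R) is created in the ring closure. There is no substrate bias, so the enamide face is to be chosen by a chiral binaphthyl phosphoric acid.

Key step: step 8

Assumption: the sense of induction of the chiral acid in this closure cannot be predicted. The route is written for the enantiomer of the acid that gives the R-lactam in step 8.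

**Step 1**
Reactants: 1 3-(methylamino)propan-1-ol
Product: 2 tert-butyl (3-hydroxypropyl)(methyl)carbamate
Conditions: Boc2O (1.05 equiv), CH2Cl2, 0 °C to rt
Reagents that add atoms: di-tert-butyl dicarbonate, CC(C)(C)OC(=O)OC(=O)OC(C)(C)C
Why: Boc protection (N-acylation by the dicarbonate); the secondary amine is far more nucleophilic than the primary alcohol, so the carbamate should form selectively without added base.

**Step 2**
Reactants: 2 tert-butyl (3-hydroxypropyl)(methyl)carbamate
Product: 3 tert-butyl (3-bromopropyl)(methyl)carbamate
Conditions: CBr4, PPh3, CH2Cl2, 0 °C
Reagents that add atoms: carbon tetrabromide, BrC(Br)(Br)Br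
Why: Appel reaction; the primary alcohol is activated as its alkoxyphosphonium salt and displaced by bromide (SN2) at a temperature low enough that the carbamate carbonyl should not close an oxazinanone.

**Step 3**
Reactants: 3 tert-butyl (3-bromopropyl)(methyl)carbamate; 4 N,N'-dimethylbutane-1,4-diamine (5 equiv)
Product: 5 tert-butyl methyl{3-[methyl(4-(methylamino)butyl)amino]propyl}carbamate
Conditions: K2CO3, MeCN, 45 °C; excess 4 distilled off
Reagents that add atoms: none
Why: SN2 N-alkylation of a secondary amine by a primary bromide; the fivefold excess of the symmetrical diamine should hold the reaction at mono-alkylation, and the volatile excess is recovered.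

**Step 4**
Reactants: 5 tert-butyl methyl{3-[methyl(4-(methylamino)butyl)amino]propyl}carbamate; 6 acrylonitrile (1.2 equiv)
Product: 7 tert-butyl {3-[{4-[(2-cyanoethyl)(methyl)amino]butyl}(methyl)amino]propyl}(methyl)carbamate
Conditions: MeOH, rt
Reagents that add atoms: none
Why: cyanoethylation (aza-Michael addition to acrylonitrile); the single N–H amine of 5 should add cleanly, since the tertiary amines and the carbamate have no N–H with which to form a stable adduct.

**Step 5**
Reactants: 7 tert-butyl {3-[{4-[(2-cyanoethyl)(methyl)amino]butyl}(methyl)amino]propyl}(methyl)carbamate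
Product: 8 N12-Boc-N4,N9,N12-trimethylspermine, tert-butyl {3-[{4-[(3-aminopropyl)(methyl)amino]butyl}(methyl)amino]propyl}(methyl)carbamate
Conditions: H2 (4 bar), Raney Ni, 7 M NH3 in MeOH, rt
Reagents that add atoms: none
Why: catalytic hydrogenation of a nitrile to the primary amine, the classical second half of polyamine chain extension; ammonia suppresses secondary-amine formation and the carbamate is inert.

**Step 6**
Reactants: 8 N12-Boc-N4,N9,N12-trimethylspermine; 9 (E)-hexadec-2-enoic acid
Product: 10 N1-[(E)-hexadec-2-enoyl]-N12-Boc-N4,N9,N12-trimethylspermine
Conditions: N,N'-diisopropylcarbodiimide, 1-hydroxybenzotriazole, CH2Cl2, 0 °C to rt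
Reagents that add atoms: none
Why: carbodiimide-mediated amide coupling; only the primary amine of 8 can be acylated, and the mild activation avoids the vinylketene pathway of enoyl chlorides, so the E-alkene should stay conjugated.

**Step 7**
Reactants: 10 N1-[(E)-hexadec-2-enoyl]-N12-Boc-N4,N9,N12-trimethylspermine
Product: 11 N1-[(E)-hexadec-2-enoyl]-N4,N9,N12-trimethylspermine, (E)-N-{3-[methyl(4-{methyl[3-(methylamino)propyl]amino}butyl)amino]propyl}hexadec-2-enamide
Conditions: CF3CO2H, CH2Cl2, 0 °C to rt; then cold aq NaOH, extraction, used at once
Reagents that add atoms: none
Why: acidolytic Boc removal (cleavage of a tert-butyl carbamate); the enamide and the tertiary amines tolerate trifluoroacetic acid, and the free base is liberated cold and used directly so that intermolecular conjugate addition has no time to start.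

**Step 8**
Reactants: 11 N1-[(E)-hexadec-2-enoyl]-N4,N9,N12-trimethylspermine
Product: 12 (4R)-5,9,14-trimethyl-4-tridecyl-1,5,9,14-tetraazacycloheptadecan-2-one (target)
Conditions: 3,3'-bis(2,4,6-triisopropylphenyl)-1,1'-binaphthyl-2,2'-diyl hydrogen phosphate (20 mol%; enantiomer chosen for (R)-12), toluene, 2 mM (slow addition of 11), 40 °C; aq Na2CO3 wash
Reagents that add atoms: none
Why: Proposed new method: the free methylamino terminus adds to C3 of the (E)-enamide (aza-Michael addition) and the resulting amide enol is protonated at C2, which forms the N–C3 bond and closes the 17-membered ring in a 17-endo-trig mode. The closest known reactions are racemic thermal macrocyclising aza-Michael additions of polyamine nitrogens to enoyl amides, and chiral-phosphoric-acid-catalysed intramolecular aza-Michael additions that give 5- and 6-membered rings. Because the basic chain deprotonates the acid, the catalyst is expected to act as an ammonium phosphate ion pair: the phosphate bridges the lactam-to-be N–H and the N–H of the attacking amine while a chain ammonium hydrogen-bonds the carbonyl oxygen, a proton shuttle that the uncatalysed background in toluene lacks. The new stereocentre C3 has no substrate control, so its R configuration has to come from the enamide face left open by the 3,3'-aryl groups of the bound phosphate. Chemoselectivity for the terminal nitrogen follows from its being the only N–H amine (adducts of the two tertiary amines are zwitterions that revert), the secondary amide N–H gives the catalyst its anchor, and ring formation over oligomerisation is secured by the 2 mM dilution with slow addition.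

**Compound list**
1 | 3-(methylamino)propan-1-ol | CNCCCO | starting material
2 | tert-butyl (3-hydroxypropyl)(methyl)carbamate | CN(CCCO)C(=O)OC(C)(C)C | intermediate
3 | tert-butyl (3-bromopropyl)(methyl)carbamate | CN(CCCBr)C(=O)OC(C)(C)C | intermediate
4 | N,N'-dimethylbutane-1,4-diamine | CNCCCCNC | starting material
5 | tert-butyl methyl{3-[methyl(4-(methylamino)butyl)amino]propyl}carbamate | CNCCCCN(C)CCCN(C)C(=O)OC(C)(C)C | intermediate
6 | acrylonitrile | C=CC#N | starting material
7 | tert-butyl {3-[{4-[(2-cyanoethyl)(methyl)amino]butyl}(methyl)amino]propyl}(methyl)carbamate | N#CCCN(C)CCCCN(C)CCCN(C)C(=O)OC(C)(C)C | intermediate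
8 | N12-Boc-N4,N9,N12-trimethylspermine | NCCCN(C)CCCCN(C)CCCN(C)C(=O)OC(C)(C)C | intermediate
9 | (E)-hexadec-2-enoic acid | CCCCCCCCCCCCC/C=C/C(=O)O | starting material
10 | N1-[(E)-hexadec-2-enoyl]-N12-Boc-N4,N9,N12-trimethylspermine | CCCCCCCCCCCCC/C=C/C(=O)NCCCN(C)CCCCN(C)CCCN(C)C(=O)OC(C)(C)C | intermediate
11 | N1-[(E)-hexadec-2-enoyl]-N4,N9,N12-trimethylspermine | CCCCCCCCCCCCC/C=C/C(=O)NCCCN(C)CCCCN(C)CCCNC | intermediate
12 | (4R)-5,9,14-trimethyl-4-tridecyl-1,5,9,14-tetraazacycloheptadecan-2-one | CCCCCCCCCCCCC[C@@H]1CC(=O)NCCCN(C)CCCCN(C)CCCN1C | target

**Step count and risks**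
Total steps: 8. Longest linear sequence: 8 steps, from 3-(methylamino)propan-1-ol (1) to 12.

Steps most likely to fail:

1. Step 8 (the proposed new method). The main risk is poor facial selectivity, because the ion-paired phosphate may be held too loosely to tell the enamide faces apart. Slow closure, oligomerisation and erosion of enantiomeric purity by retro-Michael reopening are secondary risks. The fallback sets out from 11 and gives up catalyst control in favour of resolution. Compound 11 would be closed by plain thermal aza-Michael macrocyclisation without chiral acid (2-propanol, reflux, 1 mM) to racemic 5,9,14-trimethyl-4-tridecyl-1,5,9,14-tetraazacycloheptadecan-2-one F1. The racemate would then be resolved by fractional crystallisation from ethanol/acetone as the 1:1 salt of the R-lactam with 2,3-bis(4-methylbenzoyloxy)butanedioic acid F2. The enantiomer of the acid would be chosen so that the R-amine salt is the less soluble one. Free-basing the salt with aq NaOH returns to the route at 12.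

2. Step 3. The risks are over-alkylation (a second alkylation of the diamine, quaternisation of the new tertiary amine) and consumption of the bromide by cyclisation onto its own carbamate. The fallback sets out from 2 and replaces substitution by reductive amination, which cannot quaternise and bypasses bromide 3. Alcohol 2 would be oxidised (SO3·pyridine, DMSO, Et3N, 0 °C; Parikh–Doering oxidation) to tert-butyl methyl(3-oxopropyl)carbamate F3. This aldehyde would be condensed with excess 4 and reduced in the same flask (NaBH(OAc)3, 1,2-dichloroethane, rt). The route is rejoined at 5.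

3. Step 5. The risks are loss of the cyanoethyl arm by retro-Michael cleavage and reductive coupling to secondary amines during the hydrogenation. The fallback sets out from 5, leaves out steps 4 and 5, and brings in the primary amine by a Gabriel sequence. Compound 5 would be alkylated with N-(3-bromopropyl)phthalimide (K2CO3, MeCN, 60 °C) to give tert-butyl {3-[{4-[(3-phthalimidopropyl)(methyl)amino]butyl}(methyl)amino]propyl}(methyl)carbamate F4. Hydrazinolysis (N2H4·H2O, EtOH, reflux) would release the amine, and the route is rejoined at 8.

**Further compounds**
F1 | step 8 | racemic 5,9,14-trimethyl-4-tridecyl-1,5,9,14-tetraazacycloheptadecan-2-one | CCCCCCCCCCCCCC1CC(=O)NCCCN(C)CCCCN(C)CCCN1C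
F2 | step 8 | 1:1 salt of 12 with 2,3-bis(4-methylbenzoyloxy)butanedioic acid (one enantiomer; acid stereochemistry not shown) | CCCCCCCCCCCCC[C@@H]1CC(=O)NCCCN(C)CCCCN(C)CCCN1C.C(C(C(=O)O)OC(=O)c1ccc(C)cc1)(C(=O)O)OC(=O)c1ccc(C)cc1
F3 | step 3 | tert-butyl methyl(3-oxopropyl)carbamate | CN(CCC=O)C(=O)OC(C)(C)C
F4 | step 5 | tert-butyl {3-[{4-[(3-phthalimidopropyl)(methyl)amino]butyl}(methyl)amino]propyl}(methyl)carbamate | O=C1c2ccccc2C(=O)N1CCCN(C)CCCCN(C)CCCN(C)C(=O)OC(C)(C)C
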